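**Retrosynthetic overview**

- The strategy rests on the C8' carbinol: it is allylic to the C9'=C10' styrene and 1,3-syn to the C6' carbinol, so its oxygen can arrive from the benzylic carbon C10' by 1,3-transposition and be locked as the six-membered 1,3-dioxane O6'–CH(Ph)–O8' (ring B, temporary).
- Lactone ring A (O1, C2–C6) is disconnected at C3=C4 by ring-closing metathesis of a C6 acrylate; C6 comes from allylboration of a C1' ynal and the (Z)-C1'=C2' alkene from semi-hydrogenation. A C2–C6 enoate aldehyde is avoided because it would be a labile β,γ-unsaturated aldehyde.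
- The benzylidene acetal is disconnected to a C1'–C10' (E)-ene-1,5-diol (hydroxyls at C6' and C10', alkene C8'=C9') plus benzaldehyde dimethyl acetal.
- The ene-diol comes from a C6' homoallylic alcohol and racemic 1-phenylprop-2-en-1-ol by cross-metathesis; C6' from allylboration of a C6' aldehyde; C4' from (S)-epichlorohydrin, trimethylsilylacetylene and a vinyl Grignard reagent.
- Ring order: dioxane ring B first, lactone ring A last.

Key step: step 8

Remark: locants follow the natural product (lactone O1, C2–C6; side chain C1'–C10', C1' on C6, phenyl on C10'). Racemic 1-phenylprop-2-en-1-ol is used on purpose, so the cross-metathesis product is carried as a mixture of C10' epimers that the key step should merge.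

**Route**

Step 1
Reactants: 1 (S)-epichlorohydrin; 2 trimethylsilylacetylene
Product: 3 (S)-1-chloro-5-(trimethylsilyl)pent-4-yn-2-ol
Conditions: 2, n-BuLi, THF, −78 °C; BF3·OEt2; then 1, −78 °C; aq. NH4Cl
Reagents that add atoms: none
Why: Yamaguchi–Hirao alkynylation: the lithium acetylide of 2 opens the BF3-activated epoxide at its unsubstituted ring carbon faster than it displaces chloride, so the carbinol centre of 1 is carried over unchanged as the future C4'.

Step 2
Reactants: 3 (S)-1-chloro-5-(trimethylsilyl)pent-4-yn-2-ol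
Product: 4 (S)-trimethyl[3-(oxiran-2-yl)prop-1-yn-1-yl]silane
Conditions: NaH, THF, 0 °C → rt
Reagents that add atoms: none
Why: Intramolecular Williamson etherification (3-exo-tet) of the sodium alkoxide on the primary chloride re-forms a terminal epoxide without touching the stereocentre, and an aprotic hydride base leaves the alkynyl C–Si bond intact.

Step 3
Reactants: 4 (S)-trimethyl[3-(oxiran-2-yl)prop-1-yn-1-yl]silane
Product: 5 (R)-1-(trimethylsilyl)hept-6-en-1-yn-4-ol
Conditions: CH2=CHMgBr, CuI (10 mol %), THF, −40 → −20 °C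
Reagents that add atoms: vinylmagnesium bromide, C=C[Mg]Br
Why: Copper-catalysed Grignard opening of the terminal epoxide at its CH2 carbon should give the homoallylic alcohol with C4' untouched, the silyl-capped alkyne being inert to the vinyl cuprate.

Step 4
Reactants: 5 (R)-1-(trimethylsilyl)hept-6-en-1-yn-4-ol
Product: 6 (R)-tert-butyldimethyl{[1-(trimethylsilyl)hept-6-en-1-yn-4-yl]oxy}silane
Conditions: TBSCl, imidazole, DMF, rt
Reagents that add atoms: tert-butyldimethylsilyl chloride, CC(C)(C)[Si](C)(C)Cl
Why: Standard imidazole-promoted silylation of a secondary alcohol; the silyl ether removes O4' from any later acetal formation.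

Step 5
Reactants: 6 (R)-tert-butyldimethyl{[1-(trimethylsilyl)hept-6-en-1-yn-4-yl]oxy}silane
Product: 8 (S)-3-[(tert-butyldimethylsilyl)oxy]-6-(trimethylsilyl)hex-5-ynal, via vicinal diol 7 (not isolated)
Conditions: OsO4 (2 mol %), NaIO4, 2,6-lutidine, dioxane/H2O (3:1), rt
Reagents that add atoms: osmium tetroxide, O=[Os](=O)(=O)=O (catalytic oxygen carrier); sodium periodate, [Na+].[O-]I(=O)(=O)=O
Why: Lemieux–Johnson cleavage: OsO4 dihydroxylates the monosubstituted alkene much faster than the hindered silyl alkyne and periodate cleaves the diol, 2,6-lutidine suppressing over-oxidation, to give the β-silyloxy aldehyde, which is used at once.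

Step 6
Reactants: 8 (S)-3-[(tert-butyldimethylsilyl)oxy]-6-(trimethylsilyl)hex-5-ynal
Product: 9 (4S,6S)-6-[(tert-butyldimethylsilyl)oxy]-9-(trimethylsilyl)non-1-en-8-yn-4-ol
Conditions: (−)-Ipc2BOMe [from (+)-α-pinene], CH2=CHCH2MgBr, Et2O, −78 °C → rt; 8, −78 °C; then H2O2, pH 7 buffer, MeOH, 0 °C
Reagents that add atoms: allylmagnesium bromide, C=CC[Mg]Br
Why: Brown asymmetric allylboration through a chair transition state: (−)-Ipc2B(allyl) is expected to add to the Si face of the aldehyde under reagent control, which sets C6' with its hydroxyl anti to the C4' silyloxy group (the β-silyloxy group itself exerts only weak 1,3-induction); the buffered oxidative work-up spares the alkynylsilane.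

Step 7
Reactants: 9 (4S,6S)-6-[(tert-butyldimethylsilyl)oxy]-9-(trimethylsilyl)non-1-en-8-yn-4-ol; 10 1-phenylprop-2-en-1-ol (racemic, 3 equiv)
Product: 11 (2E,5S,7S)-7-[(tert-butyldimethylsilyl)oxy]-1-phenyl-10-(trimethylsilyl)dec-2-en-9-yne-1,5-diol, both C1 (= C10') epimers
Conditions: RuCl2(H2IMes)(=CH–C6H4-2-OiPr) (second-generation Hoveyda–Grubbs catalyst, 5 mol %), CH2Cl2, 40 °C
Reagents that add atoms: none
Why: Olefin cross-metathesis of the unhindered terminal alkene with an excess of the secondary allylic alcohol should give the C8'=C9' alkene mainly as the E isomer (its geometry and the C10' configuration are both erased in step 8), the trimethylsilyl cap keeping the alkyne out of enyne metathesis.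

Step 8
Reactants: 11 ene-1,5-diol (both C10' epimers); 12 benzaldehyde dimethyl acetal (3 equiv)
Product: 14 tert-butyldimethyl({(2S)-1-[(2R,4S,6R)-2-phenyl-6-[(E)-2-phenylethenyl]-1,3-dioxan-4-yl]-5-(trimethylsilyl)pent-4-yn-2-yl}oxy)silane, via transposed styryl 1,3-diol 13 (not isolated)
Conditions: Re2O7 (5 mol %), PhCH(OMe)2, CH2Cl2, 0 °C → rt
Reagents that add atoms: none
Why: Re2O7 (with the HOReO3 it releases) converts the C10' hydroxyl into a perrhenate ester of heptavalent rhenium, which shifts oxygen from C10' to C8' by a chair-like [3,3] rearrangement or through a contact allyl cation–perrhenate ion pair; the shift is reversible, erases the C10' configuration so that both epimers of 11 converge, and is pulled forward by conjugation of the new (E)-C9'=C10' alkene with the phenyl ring. The closest known reaction type is the Re2O7-catalysed 1,3-transposition of allylic alcohols with in situ capture of the resulting 1,3-diol as a benzylidene acetal. The 1,3-dioxane closes by acid-catalysed acetal exchange at O6' followed by 6-endo-trig attack of O8' on the O6'-oxocarbenium ion, every stage being reversible. The two new stereocentres, C8' and the acetal carbon, are set under thermodynamic control by C6': only the 6',8'-syn diol gives a chair dioxane with the C5' chain, the styryl group and the phenyl group all equatorial, and an anti acetal can reopen, re-ionise at the cinnamyl-type C8'–O bond and close again. The step needs regioselectivity for oxygen at C8' (secured by styrene conjugation and by the fact that only the C8' isomer can form a six-membered acetal with O6'), syn selectivity (secured by the all-equatorial chair) and chemoselectivity (secured by the silyl ether on O4', which cannot enter an acetal, and by the silyl cap on the alkyne).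

Step 9
Reactants: 14 silyl-alkyne benzylidene acetal
Product: 15 tert-butyldimethyl({(2S)-1-[(2R,4S,6R)-2-phenyl-6-[(E)-2-phenylethenyl]-1,3-dioxan-4-yl]pent-4-yn-2-yl}oxy)silane
Conditions: K2CO3, MeOH, rt
Reagents that add atoms: none
Why: Carbonate-catalysed methanolysis cleaves only the C(sp)–Si bond; the secondary silyl ether and the benzylidene acetal are stable to K2CO3/MeOH.

Step 10
Reactants: 15 terminal alkyne
Product: 16 (5S)-5-[(tert-butyldimethylsilyl)oxy]-6-[(2R,4S,6R)-2-phenyl-6-[(E)-2-phenylethenyl]-1,3-dioxan-4-yl]hex-2-ynal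
Conditions: n-BuLi, THF, −78 °C; DMF, −78 → 0 °C; inverse quench into aq. KH2PO4
Reagents that add atoms: N,N-dimethylformamide, CN(C)C=O
Why: Formylation of the lithium acetylide with DMF: the tetrahedral hemiaminal alkoxide survives until the buffered inverse quench releases the ynal, and the acetylide forms much faster than any metalation of the acetal C–H at −78 °C.

Step 11
Reactants: 16 ynal
Product: 17 (4R,8S)-8-[(tert-butyldimethylsilyl)oxy]-9-[(2R,4S,6R)-2-phenyl-6-[(E)-2-phenylethenyl]-1,3-dioxan-4-yl]non-1-en-5-yn-4-ol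
Conditions: (+)-Ipc2BOMe [from (−)-α-pinene], CH2=CHCH2MgBr, Et2O, −78 °C → rt; 16, −100 °C; then H2O2, pH 7 buffer, MeOH, 0 °C
Reagents that add atoms: allylmagnesium bromide, C=CC[Mg]Br
Why: Brown asymmetric allylboration with the antipodal reagent: (+)-Ipc2B(allyl) is expected to add to the Re face of the ynal and set C6 as R under reagent control, since the nearest existing stereocentre lies beyond the linear alkyne and cannot interfere.

Step 12
Reactants: 17 enynol
Product: 18 (4R,5Z,8S)-8-[(tert-butyldimethylsilyl)oxy]-9-[(2R,4S,6R)-2-phenyl-6-[(E)-2-phenylethenyl]-1,3-dioxan-4-yl]nona-1,5-dien-4-ol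
Conditions: H2 (1 atm), Pd/CaCO3–Pb(OAc)2 (Lindlar catalyst), quinoline, EtOAc, rt, stopped after 1 equiv H2
Reagents that add atoms: none
Why: Lindlar semi-hydrogenation delivers H2 syn to the alkyne to give the (Z)-C1'=C2' alkene, the lead- and quinoline-poisoned catalyst sparing the terminal alkene, the styrene and the benzylic acetal if hydrogen uptake is monitored.

Step 13
Reactants: 18 dienol
Product: 19 (4R,5Z,8S)-8-[(tert-butyldimethylsilyl)oxy]-9-[(2R,4S,6R)-2-phenyl-6-[(E)-2-phenylethenyl]-1,3-dioxan-4-yl]nona-1,5-dien-4-yl prop-2-enoate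
Conditions: acryloyl chloride, Et3N, DMAP (cat.), CH2Cl2, −20 → 0 °C
Reagents that add atoms: acryloyl chloride, C=CC(=O)Cl
Why: Acylation of the secondary allylic alcohol with an acid chloride under amine base (DMAP catalysis) gives the acrylate with C6 untouched.

Step 14
Reactants: 19 acrylate
Product: 20 (6R)-6-{(1Z,4S)-4-[(tert-butyldimethylsilyl)oxy]-5-[(2R,4S,6R)-2-phenyl-6-[(E)-2-phenylethenyl]-1,3-dioxan-4-yl]pent-1-en-1-yl}-5,6-dihydro-2H-pyran-2-one
Conditions: RuCl2(PCy3)2(=CHPh) (first-generation Grubbs catalyst, 10 mol %), CH2Cl2 (0.003 M), 40 °C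
Reagents that add atoms: none
Why: Ring-closing metathesis: the ruthenium carbene forms at the terminal allyl alkene and closes the six-membered ring onto the acrylate, which fixes the cis C3=C4 alkene of ring A, while the first-generation catalyst leaves the 1,2-disubstituted C1'=C2' and styryl alkenes alone at high dilution.

Step 15
Reactants: 20 protected lactone
Product: 21 (6R)-6-[(1Z,4S,6R,8R,9E)-4,6,8-trihydroxy-10-phenyldeca-1,9-dien-1-yl]-5,6-dihydro-2H-pyran-2-one (CNP0368533.3)
Conditions: CSA (0.3 equiv), MeOH, 0 °C → rt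
Reagents that add atoms: none
Why: Acid-catalysed transacetalisation of the benzylidene acetal and methanolysis of the secondary silyl ether under catalytic sulfonic acid at low temperature should release the triol without ionising the cinnamyl-type C8' carbinol or opening the lactone.

**Compound list**

1 | (S)-epichlorohydrin | ClC[C@@H]1CO1 | starting material
2 | trimethylsilylacetylene | C#C[Si](C)(C)C | starting material
3 | (S)-1-chloro-5-(trimethylsilyl)pent-4-yn-2-ol | ClC[C@@H](O)CC#C[Si](C)(C)C | intermediate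
4 | (S)-trimethyl[3-(oxiran-2-yl)prop-1-yn-1-yl]silane | C[Si](C)(C)C#CC[C@H]1CO1 | intermediate
5 | (R)-1-(trimethylsilyl)hept-6-en-1-yn-4-ol | C=CC[C@@H](O)CC#C[Si](C)(C)C | intermediate
6 | (R)-tert-butyldimethyl{[1-(trimethylsilyl)hept-6-en-1-yn-4-yl]oxy}silane | C=CC[C@@H](O[Si](C)(C)C(C)(C)C)CC#C[Si](C)(C)C | intermediate
7 | (4S)-4-[(tert-butyldimethylsilyl)oxy]-7-(trimethylsilyl)hept-6-yne-1,2-diol, both C2 epimers (not isolated) | OCC(O)C[C@@H](O[Si](C)(C)C(C)(C)C)CC#C[Si](C)(C)C | intermediate
8 | (S)-3-[(tert-butyldimethylsilyl)oxy]-6-(trimethylsilyl)hex-5-ynal | O=CC[C@@H](O[Si](C)(C)C(C)(C)C)CC#C[Si](C)(C)C | intermediate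
9 | (4S,6S)-6-[(tert-butyldimethylsilyl)oxy]-9-(trimethylsilyl)non-1-en-8-yn-4-ol | C=CC[C@H](O)C[C@@H](O[Si](C)(C)C(C)(C)C)CC#C[Si](C)(C)C | intermediate
10 | 1-phenylprop-2-en-1-ol (racemic) | C=CC(O)c1ccccc1 | starting material
11 | (2E,5S,7S)-7-[(tert-butyldimethylsilyl)oxy]-1-phenyl-10-(trimethylsilyl)dec-2-en-9-yne-1,5-diol, both C1 (= C10') epimers | C[Si](C)(C)C#CC[C@H](O[Si](C)(C)C(C)(C)C)C[C@@H](O)C/C=C/C(O)c1ccccc1 | intermediate
12 | benzaldehyde dimethyl acetal | COC(OC)c1ccccc1 | starting material
13 | (1E,5S,7S)-7-[(tert-butyldimethylsilyl)oxy]-1-phenyl-10-(trimethylsilyl)dec-1-en-9-yne-3,5-diol, C3 (= C8') epimers in equilibrium (not isolated) | C[Si](C)(C)C#CC[C@H](O[Si](C)(C)C(C)(C)C)C[C@@H](O)CC(O)/C=C/c1ccccc1 | intermediate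
14 | tert-butyldimethyl({(2S)-1-[(2R,4S,6R)-2-phenyl-6-[(E)-2-phenylethenyl]-1,3-dioxan-4-yl]-5-(trimethylsilyl)pent-4-yn-2-yl}oxy)silane (all-equatorial acetal) | C[Si](C)(C)C#CC[C@H](O[Si](C)(C)C(C)(C)C)C[C@@H]1C[C@H](/C=C/c2ccccc2)O[C@H](c2ccccc2)O1 | intermediate
15 | tert-butyldimethyl({(2S)-1-[(2R,4S,6R)-2-phenyl-6-[(E)-2-phenylethenyl]-1,3-dioxan-4-yl]pent-4-yn-2-yl}oxy)silane | C#CC[C@H](O[Si](C)(C)C(C)(C)C)C[C@@H]1C[C@H](/C=C/c2ccccc2)O[C@H](c2ccccc2)O1 | intermediate
16 | (5S)-5-[(tert-butyldimethylsilyl)oxy]-6-[(2R,4S,6R)-2-phenyl-6-[(E)-2-phenylethenyl]-1,3-dioxan-4-yl]hex-2-ynal | O=CC#CC[C@H](O[Si](C)(C)C(C)(C)C)C[C@@H]1C[C@H](/C=C/c2ccccc2)O[C@H](c2ccccc2)O1 | intermediate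
17 | (4R,8S)-8-[(tert-butyldimethylsilyl)oxy]-9-[(2R,4S,6R)-2-phenyl-6-[(E)-2-phenylethenyl]-1,3-dioxan-4-yl]non-1-en-5-yn-4-ol | C=CC[C@@H](O)C#CC[C@H](O[Si](C)(C)C(C)(C)C)C[C@@H]1C[C@H](/C=C/c2ccccc2)O[C@H](c2ccccc2)O1 | intermediate
18 | (4R,5Z,8S)-8-[(tert-butyldimethylsilyl)oxy]-9-[(2R,4S,6R)-2-phenyl-6-[(E)-2-phenylethenyl]-1,3-dioxan-4-yl]nona-1,5-dien-4-ol | C=CC[C@@H](O)/C=C\C[C@H](O[Si](C)(C)C(C)(C)C)C[C@@H]1C[C@H](/C=C/c2ccccc2)O[C@H](c2ccccc2)O1 | intermediate
19 | (4R,5Z,8S)-8-[(tert-butyldimethylsilyl)oxy]-9-[(2R,4S,6R)-2-phenyl-6-[(E)-2-phenylethenyl]-1,3-dioxan-4-yl]nona-1,5-dien-4-yl prop-2-enoate | C=CC[C@@H](OC(=O)C=C)/C=C\C[C@H](O[Si](C)(C)C(C)(C)C)C[C@@H]1C[C@H](/C=C/c2ccccc2)O[C@H](c2ccccc2)O1 | intermediate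
20 | (6R)-6-{(1Z,4S)-4-[(tert-butyldimethylsilyl)oxy]-5-[(2R,4S,6R)-2-phenyl-6-[(E)-2-phenylethenyl]-1,3-dioxan-4-yl]pent-1-en-1-yl}-5,6-dihydro-2H-pyran-2-one | O=C1C=CC[C@H](/C=C\C[C@H](O[Si](C)(C)C(C)(C)C)C[C@@H]2C[C@H](/C=C/c3ccccc3)O[C@H](c3ccccc3)O2)O1 | intermediate
21 | (6R)-6-[(1Z,4S,6R,8R,9E)-4,6,8-trihydroxy-10-phenyldeca-1,9-dien-1-yl]-5,6-dihydro-2H-pyran-2-one | O=C1C=CC[C@H](/C=C\C[C@H](O)C[C@@H](O)C[C@@H](O)/C=C/c2ccccc2)O1 | target

**Step count**

Total step count: 15. Longest linear sequence: 15 steps (from 1).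

**Steps most likely to fail**

Step 8 (key step). The allyl cation–perrhenate manifold may leak before acetal capture: proton loss to a 1-phenyl-1,3-diene, attack of O6' on C10' to give a cyclic allylic ether, or incomplete equilibration that leaves syn and anti acetals. The fallback uses known aldol and reduction chemistry and sets out from aldehyde 8. An Ipc2BCl-mediated boron aldol (Paterson aldol; Et3N, Et2O, −78 °C) with (E)-4-phenylbut-3-en-2-one should give the β-hydroxy enone F1. The Ipc2BCl antipode that adds the enolate to the Si face of 8 would be chosen on small scale, and any C6' epimer removed by chromatography. Narasaka–Prasad reduction (Et2BOMe, NaBH4, THF/MeOH, −78 °C) should then give the 6',8'-syn diol F2 by external hydride delivery to the boron chelate. Acetalisation of F2 with 12 (PPTS, CH2Cl2) comes back to the route at 14.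

Step 7. Turnover with the hindered secondary allylic alcohol may be slow, ruthenium hydride species may isomerise the aryl vinyl carbinol (and the product) to ketones, and the partner may be consumed by homodimerisation. The fallback sets out from 9. Cross-metathesis with crotonaldehyde (catalyst of step 7, CH2Cl2, 40 °C), a fast and E-selective partner that cannot isomerise to a ketone, should give the δ-hydroxy enal F3. 1,2-Addition of PhMgBr (2.5 equiv, THF, −78 °C; the first equivalent is spent on the C6' hydroxyl) forms the C10'–phenyl bond and comes back to the route at 11 as the same mixture of C10' epimers.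

Step 15. Acid in methanol may ionise the cinnamyl-type C8' carbinol (epimerisation, solvolysis to a methyl ether, reverse transposition), and methanol may add to or open the unsaturated lactone. The fallback sets out from 20 and splits the deprotection into two non-solvolytic operations. HF·pyridine buffered with pyridine (THF, 0 °C → rt) should remove the silyl ether and give the hydroxy acetal F4. Hydrolysis of the benzylidene acetal in AcOH/H2O (4:1, 40 °C), a weak acid in a medium where water is the only nucleophile, comes back to the route at 21.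

**Further compounds**

F1 | step 8 | (1E,5R,7S)-7-[(tert-butyldimethylsilyl)oxy]-5-hydroxy-1-phenyl-10-(trimethylsilyl)dec-1-en-9-yn-3-one | C[Si](C)(C)C#CC[C@H](O[Si](C)(C)C(C)(C)C)C[C@@H](O)CC(=O)/C=C/c1ccccc1
F2 | step 8 | (1E,3R,5S,7S)-7-[(tert-butyldimethylsilyl)oxy]-1-phenyl-10-(trimethylsilyl)dec-1-en-9-yne-3,5-diol | C[Si](C)(C)C#CC[C@H](O[Si](C)(C)C(C)(C)C)C[C@@H](O)C[C@@H](O)/C=C/c1ccccc1
F3 | step 7 | (2E,5S,7S)-7-[(tert-butyldimethylsilyl)oxy]-5-hydroxy-10-(trimethylsilyl)dec-2-en-9-ynal | C[Si](C)(C)C#CC[C@H](O[Si](C)(C)C(C)(C)C)C[C@@H](O)C/C=C/C=O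
F4 | step 15 | (6R)-6-{(1Z,4S)-4-hydroxy-5-[(2R,4R,6R)-2-phenyl-6-[(E)-2-phenylethenyl]-1,3-dioxan-4-yl]pent-1-en-1-yl}-5,6-dihydro-2H-pyran-2-one | O=C1C=CC[C@H](/C=C\C[C@H](O)C[C@@H]2C[C@H](/C=C/c3ccccc3)O[C@H](c3ccccc3)O2)O1
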